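**Retrosynthetic overview**
- Target ⇐ C6 ketone reduction and carbonylative p‑hydroxybenzoylation of a cis‑fused hydroazulenone that already carries the C10 tiglate.
- Hydroazulenone ⇐ pinacol‑type 1,2‑shift of a trans‑decalin triol C5‑mesylate: C1 migrates from C6 to C5, so ring A contracts 6→5 while ring B expands 6→7.
- Triol ⇐ hydroxyl‑directed dihydroxylation of the ring A alkene; ring B ⇐ ring‑closing metathesis of a vinyl arm (on C10) and a 2‑methylallyl arm (on C6).
- The two arms ⇐ Felkin‑type allylzinc addition to the ring A ketone and an enantioselective boron aldol with acrolein (sets C1 and C10).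
- Ring order: ring A (cyclohexenone, deacetylative annulation) first, ring B (metathesis) second, then both reshaped to the 5/7 skeleton in one step.

Assumption: C1–C10 are the daucane atom numbers of the target (C1 quaternary CH3 carbon, C4 isopropyl carbinol, C5 ring‑fusion CH, C6 aroyloxy carbon, C8 methyl alkene carbon, C10 tigloyloxy carbon); ring A ends as the cyclopentane, ring B as the cycloheptene.
Assumption: the Ipc2BCl enantiomer is chosen to deliver 9 as drawn; the sense of induction is to be established on the first run.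

**Step 1**
Reactants: 1 3-methylpentane-2,4-dione; 2 4-methylpent-1-en-3-one
Product: 4 6-methyl-3-(propan-2-yl)cyclohex-2-en-1-one (racemic), via triketone Michael adduct 3 (not isolated)
Conditions: NaOMe (0.2 equiv), MeOH, 0 °C, then reflux
Reagents that add atoms: none
Why: Michael addition of the doubly activated carbon, then methoxide retro‑Claisen deacetylation and intramolecular aldol condensation (deacetylative Robinson‑type annulation), in which only the acetyl CH3/isopropyl ketone pairing can dehydrate to a conjugated enone; the C1 stereocentre is racemic here and is erased in step 2.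

**Step 2**
Reactants: 4 6-methyl-3-(propan-2-yl)cyclohex-2-en-1-one; 5 prop-2-enal
Product: 9 (6S)-6-[(1S)-1-hydroxyprop-2-en-1-yl]-6-methyl-3-(propan-2-yl)cyclohex-2-en-1-one, via lithium dienolate 6 (not isolated), via boron dienolate 7 (not isolated), via boron aldolate 8 (not isolated)
Conditions: LiN(iPr)2, Et2O, −78 °C; Ipc2BCl (enantiomer giving 9), −78 to 0 °C; 5, −78 °C; then MeOH, pH 7 buffer, H2O2, 0 °C
Reagents that add atoms: none
Why: Proposed new method: a reagent‑controlled boron aldol of a fully substituted, cross‑conjugated enol diisopinocampheylborinate made by Li→B exchange from the kinetic α′‑dienolate; the ring fixes the enolate geometry (CH3 cis to O), the closed Zimmerman–Traxler chair with vinyl equatorial gives only 1,2‑addition and the C1/C10 relative configuration, and the Ipc ligands differentiate the enolate faces through that cis‑methyl group as they do for Z‑enol borinates, so the C1 quaternary centre and the C10 carbinol are set together; closest known reaction: the Ipc2B‑mediated (Paterson‑type) aldol of ethyl‑ketone Z‑enol borinates, not yet shown for tetrasubstituted enolates forming a quaternary centre.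

**Step 3**
Reactants: 9 (6S)-6-[(1S)-1-hydroxyprop-2-en-1-yl]-6-methyl-3-(propan-2-yl)cyclohex-2-en-1-one; 10 (2E)-2-methylbut-2-enoyl chloride
Product: 11 (1S)-1-[(1S)-1-methyl-2-oxo-4-(propan-2-yl)cyclohex-3-en-1-yl]prop-2-en-1-yl (2E)-2-methylbut-2-enoate
Conditions: 10 (1.5 equiv), pyridine, DMAP (0.1 equiv), CH2Cl2, 0 °C to rt
Reagents that add atoms: none
Why: DMAP‑catalysed acyl transfer (esterification) on the only hydroxyl; C1 is quaternary so no β‑elimination is possible, the final C10 ester is in place and the arm becomes bulky and non‑chelating for step 4.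

**Step 4**
Reactants: 11 (1S)-1-[(1S)-1-methyl-2-oxo-4-(propan-2-yl)cyclohex-3-en-1-yl]prop-2-en-1-yl (2E)-2-methylbut-2-enoate; 12 3-bromo-2-methylprop-1-ene
Product: 13 (1S)-1-[(1S,2S)-2-hydroxy-1-methyl-2-(2-methylprop-2-en-1-yl)-4-(propan-2-yl)cyclohex-3-en-1-yl]prop-2-en-1-yl (2E)-2-methylbut-2-enoate
Conditions: Zn dust, 12, THF, 0 °C; then 11, −40 to 0 °C; H2O work‑up
Reagents that add atoms: none
Why: Barbier‑type allylzinc 1,2‑addition that spares the ester; Felkin–Anh attack anti to the bulky acyloxyallyl arm on the α‑quaternary carbon sets C6 with the 2‑methylallyl group cis to the C1 methyl, which is also the more stable isomer (both large groups trans) should the addition revert.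

**Step 5**
Reactants: 13 (1S)-1-[(1S,2S)-2-hydroxy-1-methyl-2-(2-methylprop-2-en-1-yl)-4-(propan-2-yl)cyclohex-3-en-1-yl]prop-2-en-1-yl (2E)-2-methylbut-2-enoate
Product: 14 (1S,4aS,8aS)-4a-hydroxy-3,8a-dimethyl-6-(propan-2-yl)-1,4,4a,7,8,8a-hexahydronaphthalen-1-yl (2E)-2-methylbut-2-enoate (trans‑fused)
Conditions: second‑generation Hoveyda–Grubbs catalyst (5 mol%), toluene, 80 °C
Reagents that add atoms: none
Why: Ring‑closing metathesis of the vinyl and 2‑methylallyl arms closes ring B as a trisubstituted cyclohexene (C8=C9 with the C8 methyl); the hindered ring A alkene and the conjugated tiglate alkene are inert and no stereocentre is touched.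

**Step 6**
Reactants: 14 (1S,4aS,8aS)-4a-hydroxy-3,8a-dimethyl-6-(propan-2-yl)-1,4,4a,7,8,8a-hexahydronaphthalen-1-yl (2E)-2-methylbut-2-enoate
Product: 16 (1S,4aR,5S,6R,8aS)-4a,5,6-trihydroxy-3,8a-dimethyl-6-(propan-2-yl)-1,4,4a,5,6,7,8,8a-octahydronaphthalen-1-yl (2E)-2-methylbut-2-enoate, via osmate ester 15 (not isolated)
Conditions: OsO4 (1.05 equiv), TMEDA (1.1 equiv), CH2Cl2, −78 °C; then aq. Na2SO3, THF, 60 °C
Reagents that add atoms: osmium tetroxide, O=[Os](=O)(=O)=O
Why: Hydrogen‑bond‑directed (Donohoe‑type) syn‑dihydroxylation: the axial allylic C6–OH delivers OsO4·TMEDA to the ring A alkene on its own face, which is also the face anti to the axial angular CH3, setting C4 and C5; the ring B alkene has only an allylic ester (no H‑bond donor) and the tiglate alkene is electron‑poor.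

**Step 7**
Reactants: 16 (1S,4aR,5S,6R,8aS)-4a,5,6-trihydroxy-3,8a-dimethyl-6-(propan-2-yl)-1,4,4a,5,6,7,8,8a-octahydronaphthalen-1-yl (2E)-2-methylbut-2-enoate
Product: 18 (3R,3aR,8S,8aR)-3-hydroxy-6,8a-dimethyl-4-oxo-3-(propan-2-yl)-1,2,3,3a,4,5,8,8a-octahydroazulen-8-yl (2E)-2-methylbut-2-enoate, via C5 mesylate 17 (not isolated)
Conditions: MeSO2Cl, Et3N, CH2Cl2, −20 °C; then Et3Al, CH2Cl2, −78 to −20 °C; aq. potassium sodium tartrate
Reagents that add atoms: none
Why: Pinacol‑type (semipinacol, Suzuki–Tsuchihashi) 1,2‑shift: only the secondary C5–OH is mesylated, the equatorial C5–OMs is antiperiplanar to the ring‑fusion bond C6–C1, and the quaternary C1 migrates with retention to C5 (inversion there) as the C6 aluminium alkoxide becomes the ketone, contracting ring A to the cyclopentane and expanding ring B to the cycloheptenone with H5 cis to the C1 methyl and C4 unchanged; the alternative shift of C3 from C4 would give a strained trans‑hydrindane, and the cis O–C4/C5/C6 arrangement excludes epoxide formation.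

**Step 8**
Reactants: 18 (3R,3aR,8S,8aR)-3-hydroxy-6,8a-dimethyl-4-oxo-3-(propan-2-yl)-1,2,3,3a,4,5,8,8a-octahydroazulen-8-yl (2E)-2-methylbut-2-enoate
Product: 19 (3R,3aS,4R,8S,8aR)-3,4-dihydroxy-6,8a-dimethyl-3-(propan-2-yl)-1,2,3,3a,4,5,8,8a-octahydroazulen-8-yl (2E)-2-methylbut-2-enoate
Conditions: NaBH4, CeCl3·7H2O, MeOH, −78 °C
Reagents that add atoms: none
Why: Luche‑type chelation‑assisted ketone reduction: hydride adds to the convex face of the cis‑fused ketone (the face of the C1 methyl and H5) while cerium bridges the C4 hydroxyl and the C6 carbonyl, giving the 1,3‑syn diol with C6–OH trans to H5; both esters survive.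

**Step 9**
Reactants: 19 (3R,3aS,4R,8S,8aR)-3,4-dihydroxy-6,8a-dimethyl-3-(propan-2-yl)-1,2,3,3a,4,5,8,8a-octahydroazulen-8-yl (2E)-2-methylbut-2-enoate; 20 tert-butyl(4-iodophenoxy)dimethylsilane; 21 carbon monoxide
Product: 23 (3R,3aS,4R,8S,8aR)-3-hydroxy-6,8a-dimethyl-8-{[(2E)-2-methylbut-2-enoyl]oxy}-3-(propan-2-yl)-1,2,3,3a,4,5,8,8a-octahydroazulen-4-yl 4-hydroxybenzoate, via silyl-protected ester 22 (not isolated)
Conditions: Pd(OAc)2 (5 mol%), Xantphos (7.5 mol%), Et3N, DMAP (0.5 equiv), CO (1 atm), toluene, 70 °C; then Bu4NF, AcOH, THF, 0 °C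
Reagents that add atoms: none
Why: Heck‑type carbonylative esterification (oxidative addition of the aryl iodide, CO insertion, acyl transfer to the secondary C6–OH while the tertiary C4–OH stays free) followed by fluoride cleavage of the aryl silyl ether; no stereocentre changes.

**Compound list**
1 | 3-methylpentane-2,4-dione | CC(=O)C(C)C(C)=O | starting material
2 | 4-methylpent-1-en-3-one | C=CC(=O)C(C)C | starting material
3 | 3-acetyl-3,7-dimethyloctane-2,6-dione | CC(=O)C(C)(CCC(=O)C(C)C)C(C)=O | intermediate (not isolated)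
4 | 6-methyl-3-(propan-2-yl)cyclohex-2-en-1-one (racemic) | CC1CCC(C(C)C)=CC1=O | intermediate
5 | prop-2-enal (acrolein) | C=CC=O | starting material
6 | lithium 6-methyl-3-(propan-2-yl)cyclohexa-1,5-dien-1-olate | [Li]OC1=C(C)CCC(C(C)C)=C1 | intermediate (not isolated)
7 | 6-methyl-3-(propan-2-yl)cyclohexa-1,5-dien-1-yl diisopinocampheylborinate (one enantiomer; the SMILES of 7 and 8 omit the stereocentres of the Ipc ligands) | CC1=C(OB(C2C(C)C3CC(C2)C3(C)C)C2C(C)C3CC(C2)C3(C)C)C=C(C(C)C)CC1 | intermediate (not isolated)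
8 | (1S)-1-[(1S)-1-methyl-2-oxo-4-(propan-2-yl)cyclohex-3-en-1-yl]prop-2-en-1-yl diisopinocampheylborinate | C=C[C@H](OB(C2C(C)C3CC(C2)C3(C)C)C2C(C)C3CC(C2)C3(C)C)[C@]1(C)CCC(C(C)C)=CC1=O | intermediate (not isolated)
9 | (6S)-6-[(1S)-1-hydroxyprop-2-en-1-yl]-6-methyl-3-(propan-2-yl)cyclohex-2-en-1-one | C=C[C@H](O)[C@]1(C)CCC(C(C)C)=CC1=O | intermediate
10 | (2E)-2-methylbut-2-enoyl chloride (tigloyl chloride) | C/C=C(\C)C(Cl)=O | starting material
11 | (1S)-1-[(1S)-1-methyl-2-oxo-4-(propan-2-yl)cyclohex-3-en-1-yl]prop-2-en-1-yl (2E)-2-methylbut-2-enoate | C/C=C(\C)C(=O)O[C@@H](C=C)[C@]1(C)CCC(C(C)C)=CC1=O | intermediate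
12 | 3-bromo-2-methylprop-1-ene | C=C(C)CBr | starting material
13 | (1S)-1-[(1S,2S)-2-hydroxy-1-methyl-2-(2-methylprop-2-en-1-yl)-4-(propan-2-yl)cyclohex-3-en-1-yl]prop-2-en-1-yl (2E)-2-methylbut-2-enoate | C/C=C(\C)C(=O)O[C@@H](C=C)[C@]1(C)CCC(C(C)C)=C[C@@]1(O)CC(C)=C | intermediate
14 | (1S,4aS,8aS)-4a-hydroxy-3,8a-dimethyl-6-(propan-2-yl)-1,4,4a,7,8,8a-hexahydronaphthalen-1-yl (2E)-2-methylbut-2-enoate | C/C=C(\C)C(=O)O[C@H]1C=C(C)C[C@]2(O)C=C(C(C)C)CC[C@@]12C | intermediate
15 | cyclic osmate ester of 16 across O5 and O6 (naphthalene locants), TMEDA adduct | C/C=C(\C)C(=O)O[C@H]1C=C(C)C[C@]2(O)[C@H]3O[Os](=O)(=O)O[C@@]3(C(C)C)CC[C@@]12C.CN(C)CCN(C)C | intermediate (not isolated)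
16 | (1S,4aR,5S,6R,8aS)-4a,5,6-trihydroxy-3,8a-dimethyl-6-(propan-2-yl)-1,4,4a,5,6,7,8,8a-octahydronaphthalen-1-yl (2E)-2-methylbut-2-enoate | C/C=C(\C)C(=O)O[C@H]1C=C(C)C[C@]2(O)[C@@H](O)[C@](O)(C(C)C)CC[C@@]12C | intermediate
17 | (1S,4aR,5S,6R,8aS)-4a,6-dihydroxy-5-[(methanesulfonyl)oxy]-3,8a-dimethyl-6-(propan-2-yl)-1,4,4a,5,6,7,8,8a-octahydronaphthalen-1-yl (2E)-2-methylbut-2-enoate | C/C=C(\C)C(=O)O[C@H]1C=C(C)C[C@]2(O)[C@@H](OS(C)(=O)=O)[C@](O)(C(C)C)CC[C@@]12C | intermediate (not isolated)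
18 | (3R,3aR,8S,8aR)-3-hydroxy-6,8a-dimethyl-4-oxo-3-(propan-2-yl)-1,2,3,3a,4,5,8,8a-octahydroazulen-8-yl (2E)-2-methylbut-2-enoate | C/C=C(\C)C(=O)O[C@H]1C=C(C)CC(=O)[C@@H]2[C@@]1(C)CC[C@@]2(O)C(C)C | intermediate
19 | (3R,3aS,4R,8S,8aR)-3,4-dihydroxy-6,8a-dimethyl-3-(propan-2-yl)-1,2,3,3a,4,5,8,8a-octahydroazulen-8-yl (2E)-2-methylbut-2-enoate | C/C=C(\C)C(=O)O[C@H]1C=C(C)C[C@@H](O)[C@@H]2[C@@]1(C)CC[C@@]2(O)C(C)C | intermediate
20 | tert-butyl(4-iodophenoxy)dimethylsilane | CC(C)(C)[Si](C)(C)Oc1ccc(I)cc1 | starting material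
21 | carbon monoxide | [C-]#[O+] | starting material
22 | (3R,3aS,4R,8S,8aR)-3-hydroxy-6,8a-dimethyl-8-{[(2E)-2-methylbut-2-enoyl]oxy}-3-(propan-2-yl)-1,2,3,3a,4,5,8,8a-octahydroazulen-4-yl 4-[(tert-butyldimethylsilyl)oxy]benzoate | C/C=C(\C)C(=O)O[C@H]1C=C(C)C[C@@H](OC(=O)c2ccc(O[Si](C)(C)C(C)(C)C)cc2)[C@@H]2[C@@]1(C)CC[C@@]2(O)C(C)C | intermediate (not isolated)
23 | (3R,3aS,4R,8S,8aR)-3-hydroxy-6,8a-dimethyl-8-{[(2E)-2-methylbut-2-enoyl]oxy}-3-(propan-2-yl)-1,2,3,3a,4,5,8,8a-octahydroazulen-4-yl 4-hydroxybenzoate | C/C=C(\C)C(=O)O[C@H]1C=C(C)C[C@@H](OC(=O)c2ccc(O)cc2)[C@@H]2[C@@]1(C)CC[C@@]2(O)C(C)C | target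

**Totals**
Total step count: 9. Longest linear sequence: 9 steps (steps 1 to 9).

**Three steps most likely to fail**

Step 2 (the proposed new boron aldol). The Li→B exchange on a hindered dienolate, the quaternary‑centre‑forming addition with bulky Ipc ligands and the level of enantiocontrol are all untested. The fallback uses known chemistry, sets out from 4 and 5 and comes back at 9. Deprotonation of 4 with LiN(iPr)2 (THF, −78 °C) gives 6, which adds to 5 to give, after aqueous work‑up, the racemic aldol, that is 9 together with its mirror image (6R)-6-[(1R)-1-hydroxyprop-2-en-1-yl]-6-methyl-3-(propan-2-yl)cyclohex-2-en-1-one F1, with the same relative configuration from the closed chair transition state. Sharpless kinetic resolution [Ti(OiPr)4, L-(+)-diisopropyl tartrate, t‑BuOOH (0.6 equiv), CH2Cl2, −20 °C] then epoxidises the fast‑reacting F1 to the erythro epoxy alcohol (6R)-6-[(S)-hydroxy[(2R)-oxiran-2-yl]methyl]-6-methyl-3-(propan-2-yl)cyclohex-2-en-1-one F2 and leaves 9, which is separated and enters step 3.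

Step 4 (facial selectivity of the 2‑methylallyl addition, which decides the trans ring fusion needed for the shift). If the ester‑bearing arm and the zinc reagent give poor selectivity, the fallback changes the controlling group and the order of events; it sets out from 9 and comes back at 14. Silylation of 9 (t‑BuMe2SiOTf, 2,6‑lutidine) gives (6S)-6-[(1S)-1-[(tert-butyldimethylsilyl)oxy]prop-2-en-1-yl]-6-methyl-3-(propan-2-yl)cyclohex-2-en-1-one F3. With no ester present, the hard reagent (2‑methylallyl)magnesium chloride with CeCl3 (THF, −78 °C) can be used, and it adds anti to the very bulky, non‑chelating silyloxyallyl arm to give (1S,6S)-6-[(1S)-1-[(tert-butyldimethylsilyl)oxy]prop-2-en-1-yl]-6-methyl-1-(2-methylprop-2-en-1-yl)-3-(propan-2-yl)cyclohex-2-en-1-ol F4. Ring‑closing metathesis (second‑generation Hoveyda–Grubbs catalyst) gives (1S,4aS,8aS)-1-[(tert-butyldimethylsilyl)oxy]-3,8a-dimethyl-6-(propan-2-yl)-1,7,8,8a-tetrahydronaphthalen-4a(4H)-ol F5, Bu4NF gives (1S,4aS,8aS)-3,8a-dimethyl-6-(propan-2-yl)-1,7,8,8a-tetrahydronaphthalene-1,4a(4H)-diol F6, and acylation of the secondary allylic hydroxyl with 10 (pyridine, DMAP) gives 14.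

Step 9 (carbonylative esterification). The C6 hydroxyl is hindered, and zerovalent palladium could ionise the allylic C10 tiglate. The fallback avoids palladium; it sets out from 19 and comes back at 22. (4-Bromophenoxy)(tert-butyl)dimethylsilane F7 undergoes bromine–lithium exchange (n‑BuLi, THF, −78 °C) to [4-[(tert-butyldimethylsilyl)oxy]phenyl]lithium F8, which is carboxylated with CO2 to 4-[(tert-butyldimethylsilyl)oxy]benzoic acid F9. Yamaguchi esterification of 19 with F9 (2,4,6‑trichlorobenzoyl chloride, Et3N, then DMAP, toluene) gives 22, which is desilylated with Bu4NF/AcOH as in step 9.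

**Further compounds**
F1 | step 2 | (6R)-6-[(1R)-1-hydroxyprop-2-en-1-yl]-6-methyl-3-(propan-2-yl)cyclohex-2-en-1-one | C=C[C@@H](O)[C@@]1(C)CCC(C(C)C)=CC1=O
F2 | step 2 | (6R)-6-[(S)-hydroxy[(2R)-oxiran-2-yl]methyl]-6-methyl-3-(propan-2-yl)cyclohex-2-en-1-one | O[C@H]([C@H]1CO1)[C@@]2(C)CCC(C(C)C)=CC2=O
F3 | step 4 | (6S)-6-[(1S)-1-[(tert-butyldimethylsilyl)oxy]prop-2-en-1-yl]-6-methyl-3-(propan-2-yl)cyclohex-2-en-1-one | C=C[C@H](O[Si](C)(C)C(C)(C)C)[C@]1(C)CCC(C(C)C)=CC1=O
F4 | step 4 | (1S,6S)-6-[(1S)-1-[(tert-butyldimethylsilyl)oxy]prop-2-en-1-yl]-6-methyl-1-(2-methylprop-2-en-1-yl)-3-(propan-2-yl)cyclohex-2-en-1-ol | C=C[C@H](O[Si](C)(C)C(C)(C)C)[C@]1(C)CCC(C(C)C)=C[C@@]1(O)CC(C)=C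
F5 | step 4 | (1S,4aS,8aS)-1-[(tert-butyldimethylsilyl)oxy]-3,8a-dimethyl-6-(propan-2-yl)-1,7,8,8a-tetrahydronaphthalen-4a(4H)-ol | CC(C)(C)[Si](C)(C)O[C@H]1C=C(C)C[C@]2(O)C=C(C(C)C)CC[C@@]12C
F6 | step 4 | (1S,4aS,8aS)-3,8a-dimethyl-6-(propan-2-yl)-1,7,8,8a-tetrahydronaphthalene-1,4a(4H)-diol | O[C@H]1C=C(C)C[C@]2(O)C=C(C(C)C)CC[C@@]12C
F7 | step 9 | (4-bromophenoxy)(tert-butyl)dimethylsilane | CC(C)(C)[Si](C)(C)Oc1ccc(Br)cc1
F8 | step 9 | [4-[(tert-butyldimethylsilyl)oxy]phenyl]lithium | CC(C)(C)[Si](C)(C)Oc1ccc([Li])cc1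
F9 | step 9 | 4-[(tert-butyldimethylsilyl)oxy]benzoic acid | CC(C)(C)[Si](C)(C)Oc1ccc(cc1)C(=O)O
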